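**Strategy**

The 1,2-dioxane (O1, O2, C3–C6) is closed at C5–C6. The feature exploited is C6, a peroxide-bearing quaternary carbon next to the ring CH2 (C5) and the ethyl-bearing C4: C6 is generated as a peroxycarbenium ion, while C4, C5 and the inner ethyl carbon are stored as a trans-(silylmethyl)cyclopropane. Strain-release opening of that cyclopropane by the tethered cation forms C5–C6, sets C6 under control of C3 and C4, and unveils the C4 ethyl group as vinyl in one operation. The precursor is an acyclic mixed peroxyketal of an ethyl alkynyl ketone, joined through O–O to C3 of a methyl β-peroxy ester that carries the cyclopropane. Diimide reduction and a Julia–Kocienski olefination complete the side chain.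

Key step: step 14

Remark: compound 1 and both enantiomers of the dioxaborolane controller of step 9 are taken as catalogue chemicals; the ketal carbon made in step 6 is carried as both epimers because it is ionised in step 14.

**Route**

Step 1
Reactants: 1 (4S)-4-benzyl-3-butanoyl-1,3-oxazolidin-2-one; 2 3-bromoprop-1-yne
Product: 3 (4S)-4-benzyl-3-[(2R)-2-ethylpent-4-ynoyl]-1,3-oxazolidin-2-one
Conditions: NaN(SiMe3)2, THF, −78 °C; then 2, −78 to −30 °C
Reagents that add atoms: none
Why: Evans auxiliary alkylation, in which the chelated Z-sodium enolate is alkylated on the face opposite the benzyl group and so sets the side-chain stereocentre as (R).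

Step 2
Reactants: 3 (4S)-4-benzyl-3-[(2R)-2-ethylpent-4-ynoyl]-1,3-oxazolidin-2-one
Product: 4 (2R)-2-ethylpent-4-yn-1-ol
Conditions: LiBH4, MeOH (1 equiv), Et2O, 0 °C
Reagents that add atoms: none
Why: Reductive cleavage of the imide by hydride attack at the exocyclic carbonyl should give the primary alcohol without touching the stereocentre or the alkyne and release the auxiliary.

Step 3
Reactants: 4 (2R)-2-ethylpent-4-yn-1-ol; 5 1-phenyl-1H-tetrazole-5-thiol
Product: 6 5-{[(2R)-2-ethylpent-4-yn-1-yl]sulfanyl}-1-phenyl-1H-tetrazole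
Conditions: PPh3, DIAD, THF, 0 °C to rt
Reagents that add atoms: none
Why: Mitsunobu thioetherification, in which the acidic tetrazole thiol displaces the primary alkoxyphosphonium ion by SN2 at a carbon remote from the stereocentre.

Step 4
Reactants: 6 5-{[(2R)-2-ethylpent-4-yn-1-yl]sulfanyl}-1-phenyl-1H-tetrazole
Product: 7 5-{[(2R)-2-ethylpent-4-yn-1-yl]sulfonyl}-1-phenyl-1H-tetrazole
Conditions: (NH4)6Mo7O24·4H2O (10 mol%), 30% H2O2, EtOH, 0 °C to rt
Reagents that add atoms: hydrogen peroxide, OO
Why: Molybdate-catalysed oxidation of a sulfide with H2O2 should run cleanly to the sulfone and leave the terminal alkyne intact.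

Step 5
Reactants: 7 5-{[(2R)-2-ethylpent-4-yn-1-yl]sulfonyl}-1-phenyl-1H-tetrazole; 8 propanoyl chloride
Product: 9 (7R)-7-ethyl-8-[(1-phenyl-1H-tetrazol-5-yl)sulfonyl]oct-4-yn-3-one
Conditions: PdCl2(PPh3)2 (2 mol%), CuI (4 mol%), Et3N (1.2 equiv), THF, rt
Reagents that add atoms: none
Why: Acyl Sonogashira coupling, in which the copper acetylide transmetalates to the acylpalladium chloride and reductive elimination gives the ynone, Et3N being too weak a base to deprotonate the sulfone.

Step 6
Reactants: 9 (7R)-7-ethyl-8-[(1-phenyl-1H-tetrazol-5-yl)sulfonyl]oct-4-yn-3-one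
Product: 11 5-{[(2R)-2-ethyl-6-hydroperoxy-6-methoxyoct-4-yn-1-yl]sulfonyl}-1-phenyl-1H-tetrazole, via dimethyl ketal 10 (not isolated)
Conditions: HC(OMe)3, MeOH, p-TsOH (cat.), rt; volatiles removed; then anhydrous H2O2 in Et2O (3 equiv), p-TsOH (cat.), 0 °C
Reagents that add atoms: trimethyl orthoformate, COC(OC)OC; hydrogen peroxide, OO
Why: Acid-catalysed ketalisation followed by perhydrolysis of the ketal, in which one methoxy group is exchanged for OOH through the alkynyl-stabilised oxocarbenium ion, should give the 1-methoxy hydroperoxide as both epimers at the ketal carbon, which is of no consequence.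

Step 7
Reactants: 12 allyltrimethylsilane; 13 methyl acrylate
Product: 14 methyl (2E)-4-(trimethylsilyl)but-2-enoate
Conditions: second-generation Grubbs catalyst RuCl2(=CHPh)(H2IMes)(PCy3) (2 mol%), CH2Cl2, 40 °C
Reagents that add atoms: none
Why: Olefin cross-metathesis between an electron-rich terminal alkene and an acrylate is selective for the cross product and strongly favours the E-enoate.

Step 8
Reactants: 14 methyl (2E)-4-(trimethylsilyl)but-2-enoate
Product: 15 (2E)-4-(trimethylsilyl)but-2-en-1-ol
Conditions: i-Bu2AlH (2.2 equiv), CH2Cl2, −78 °C; aq. KNaC4H4O6 work-up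
Reagents that add atoms: none
Why: 1,2-Reduction of the enoate by the aluminium hydride at low temperature should give the E-allylic alcohol, and the neutral tartrate work-up avoids acid-induced loss of the allylsilane.

Step 9
Reactants: 15 (2E)-4-(trimethylsilyl)but-2-en-1-ol; 16 diiodomethane
Product: 17 [(1R,2R)-2-[(trimethylsilyl)methyl]cyclopropyl]methanol
Conditions: Et2Zn, 16, DME, CH2Cl2, −10 °C; (4S,5S)-2-butyl-N,N,N',N'-tetramethyl-1,3,2-dioxaborolane-4,5-dicarboxamide (1.2 equiv), −10 °C to rt
Reagents that add atoms: none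
Why: Hydroxyl-directed, dioxaborolane-controlled asymmetric Simmons–Smith cyclopropanation, in which the zinc carbenoid held by the chiral boronate–alkoxide delivers CH2 stereospecifically to one face of the E-alkene and sets both ring centres as (1R,2R), the carbinol-bearing carbon being the future C4 and the new CH2 the future C5.

Step 10
Reactants: 17 [(1R,2R)-2-[(trimethylsilyl)methyl]cyclopropyl]methanol; 18 (triphenyl-λ5-phosphanylidene)acetaldehyde
Product: 20 (2E)-3-{(1S,2R)-2-[(trimethylsilyl)methyl]cyclopropyl}prop-2-enal, via cyclopropanecarbaldehyde 19 (not isolated)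
Conditions: Dess–Martin periodinane, NaHCO3, CH2Cl2, 0 °C to rt; then 18, rt
Reagents that add atoms: none
Why: Dess–Martin oxidation to the aldehyde followed in the same flask by Wittig olefination with the stabilised formyl ylide should give the E-enal with the cyclopropane centres untouched (the descriptor of the ring carbon changes only through the priority rules).

Step 11
Reactants: 20 (2E)-3-{(1S,2R)-2-[(trimethylsilyl)methyl]cyclopropyl}prop-2-enal; 11 5-{[(2R)-2-ethyl-6-hydroperoxy-6-methoxyoct-4-yn-1-yl]sulfonyl}-1-phenyl-1H-tetrazole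
Product: 21 (3S)-3-({(7R)-7-ethyl-3-methoxy-8-[(1-phenyl-1H-tetrazol-5-yl)sulfonyl]oct-4-yn-3-yl}peroxy)-3-{(1R,2R)-2-[(trimethylsilyl)methyl]cyclopropyl}propanal
Conditions: (S)-2-[diphenyl(trimethylsilyloxy)methyl]pyrrolidine (20 mol%), PhCO2H (20 mol%), toluene, −20 °C
Reagents that add atoms: none
Why: Iminium-catalysed asymmetric conjugate addition of a hydroperoxide to an enal (organocatalytic peroxidation), in which the silyloxydiphenylmethyl group shields one face of the s-trans E-iminium ion so that the peroxide oxygen adds to C3 from the open face to give the (3S) centre, while protonation of the enamine at low temperature with the acid co-catalyst should outrun epoxide closure.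

Step 12
Reactants: 21 the β-peroxy aldehyde
Product: 22 (3S)-3-({(7R)-7-ethyl-3-methoxy-8-[(1-phenyl-1H-tetrazol-5-yl)sulfonyl]oct-4-yn-3-yl}peroxy)-3-{(1R,2R)-2-[(trimethylsilyl)methyl]cyclopropyl}propanoic acid
Conditions: NaClO2, NaH2PO4, 2-methylbut-2-ene, t-BuOH/H2O, 0 °C
Reagents that add atoms: sodium chlorite, [Na+].[O-]Cl=O
Why: Pinnick oxidation converts the aldehyde into the acid under buffered, mildly acidic conditions that should spare the peroxyketal, the silane and the β-peroxy stereocentre.

Step 13
Reactants: 22 the β-peroxy acid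
Product: 23 methyl (3S)-3-({(7R)-7-ethyl-3-methoxy-8-[(1-phenyl-1H-tetrazol-5-yl)sulfonyl]oct-4-yn-3-yl}peroxy)-3-{(1R,2R)-2-[(trimethylsilyl)methyl]cyclopropyl}propanoate
Conditions: TMSCHN2, MeOH/toluene, 0 °C
Reagents that add atoms: (trimethylsilyl)diazomethane, C[Si](C)(C)C=[N+]=[N-]
Why: Esterification with (trimethylsilyl)diazomethane proceeds by proton transfer and SN2 attack of the carboxylate on the methyldiazonium ion, without any base that could trigger β-elimination of the peroxide.

Step 14
Reactants: 23 the acyclic peroxyketal ester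
Product: 24 methyl 2-[(3S,4R,6R)-4-ethenyl-6-ethyl-6-{(4R)-4-ethyl-5-[(1-phenyl-1H-tetrazol-5-yl)sulfonyl]pent-1-yn-1-yl}-1,2-dioxan-3-yl]acetate
Conditions: TMSOTf (0.3 equiv), 2,6-di-tert-butyl-4-methylpyridine (0.1 equiv), CH2Cl2, −78 to −40 °C
Reagents that add atoms: none
Why: Proposed new method: TMSOTf removes the methoxy group of the mixed peroxyketal to give an alkynyl-stabilised peroxycarbenium ion at C6, which is attacked with inversion by the distal cyclopropane CH2 (C5) in a homo-Sakurai SE2 opening of the C5–CH σ bond, and the resulting β-silyl cation expels Me3Si+ (regenerating the promoter) to leave the C4 vinyl group; the reasoning is that a (silylmethyl)cyclopropane is the σ-bond homologue of an allylsilane. The closest known reaction types are the Lewis-acid trapping and cyclisation of peroxycarbenium ions by allylsilanes and alkenes and the homoallylation of oxocarbenium ions by (cyclopropylmethyl)silanes. The 1,2-dioxane closes in a 6-exo-tet mode (the cleaved ring bond lies outside the new ring), and the five-membered closure at the proximal cyclopropane carbon C4 is excluded because the three-atom O–O–C tether cannot reach the backside of that carbon. C3 and C4 enter unchanged (C4 is a spectator carbon of the cyclopropane), while the new C6 centre is set in a chair-like transition state in which the departing cyclopropane carbon lies antiperiplanar to the forming bond and hence equatorial on C4, the cis C3 side chain is axial, and the peroxycarbenium ion turns its slim alkynyl group syn to O2 (axial) and its ethyl group anti (equatorial, cis to the C4 vinyl group). The step needs ionisation at the ketal carbon only, C–C over C–O capture, and alkynyl-axial over ethyl-axial selectivity; these are secured by the more basic methoxy oxygen, the enforced proximity of C5, and the much smaller steric demand of a linear sp substituent than of ethyl.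

Step 15
Reactants: 24 the vinyl alkynyl dioxane
Product: 25 methyl 2-[(3S,4S,6S)-4,6-diethyl-6-{(4R)-4-ethyl-5-[(1-phenyl-1H-tetrazol-5-yl)sulfonyl]pentyl}-1,2-dioxan-3-yl]acetate
Conditions: KO2CN=NCO2K (large excess, in portions), AcOH, MeOH/CH2Cl2, 0 °C to rt
Reagents that add atoms: none
Why: Diimide generated in situ transfers H2 through a concerted cyclic transition state to the vinyl group and twice to the alkyne, and should leave the O–O bond, the ester, the sulfone and all stereocentres untouched.

Step 16
Reactants: 25 the saturated sulfone; 26 propanal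
Product: 27 methyl 2-[(3S,4S,6S)-4,6-diethyl-6-[(4R,5E)-4-ethyloct-5-en-1-yl]-1,2-dioxan-3-yl]acetate
Conditions: KN(SiMe3)2 (1.05 equiv), DME, −60 °C, 20 min; then 26, −60 °C to rt
Reagents that add atoms: none
Why: Julia–Kocienski olefination, in which the potassiated sulfone adds to propanal and Smiles rearrangement with anti-elimination of SO2 and the tetrazolate should give mainly the E-alkene, the sulfone CH2 being deprotonated in preference to the ester CH2 so that the β-peroxy ester and the adjacent stereocentre are not disturbed.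

**Compound list**

1 | (4S)-4-benzyl-3-butanoyl-1,3-oxazolidin-2-one | CCCC(=O)N1[C@@H](Cc2ccccc2)COC1=O | starting material
2 | 3-bromoprop-1-yne | C#CCBr | starting material
3 | (4S)-4-benzyl-3-[(2R)-2-ethylpent-4-ynoyl]-1,3-oxazolidin-2-one | CC[C@H](CC#C)C(=O)N1[C@@H](Cc2ccccc2)COC1=O | intermediate
4 | (2R)-2-ethylpent-4-yn-1-ol | CC[C@H](CC#C)CO | intermediate
5 | 1-phenyl-1H-tetrazole-5-thiol | Sc1nnnn1-c1ccccc1 | starting material
6 | 5-{[(2R)-2-ethylpent-4-yn-1-yl]sulfanyl}-1-phenyl-1H-tetrazole | CC[C@H](CC#C)CSc1nnnn1-c1ccccc1 | intermediate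
7 | 5-{[(2R)-2-ethylpent-4-yn-1-yl]sulfonyl}-1-phenyl-1H-tetrazole | CC[C@H](CC#C)CS(=O)(=O)c1nnnn1-c1ccccc1 | intermediate
8 | propanoyl chloride | CCC(=O)Cl | starting material
9 | (7R)-7-ethyl-8-[(1-phenyl-1H-tetrazol-5-yl)sulfonyl]oct-4-yn-3-one | CC[C@H](CC#CC(=O)CC)CS(=O)(=O)c1nnnn1-c1ccccc1 | intermediate
10 | 5-{[(2R)-2-ethyl-6,6-dimethoxyoct-4-yn-1-yl]sulfonyl}-1-phenyl-1H-tetrazole | CC[C@H](CC#CC(OC)(OC)CC)CS(=O)(=O)c1nnnn1-c1ccccc1 | intermediate
11 | 5-{[(2R)-2-ethyl-6-hydroperoxy-6-methoxyoct-4-yn-1-yl]sulfonyl}-1-phenyl-1H-tetrazole (both epimers at C6 of the chain) | CC[C@H](CC#CC(OC)(OO)CC)CS(=O)(=O)c1nnnn1-c1ccccc1 | intermediate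
12 | allyltrimethylsilane | C=CC[Si](C)(C)C | starting material
13 | methyl acrylate | C=CC(=O)OC | starting material
14 | methyl (2E)-4-(trimethylsilyl)but-2-enoate | C[Si](C)(C)C/C=C/C(=O)OC | intermediate
15 | (2E)-4-(trimethylsilyl)but-2-en-1-ol | C[Si](C)(C)C/C=C/CO | intermediate
16 | diiodomethane | ICI | starting material
17 | [(1R,2R)-2-[(trimethylsilyl)methyl]cyclopropyl]methanol | C[Si](C)(C)C[C@@H]1C[C@H]1CO | intermediate
18 | (triphenyl-λ5-phosphanylidene)acetaldehyde | O=CC=P(c1ccccc1)(c1ccccc1)c1ccccc1 | starting material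
19 | (1R,2R)-2-[(trimethylsilyl)methyl]cyclopropane-1-carbaldehyde | C[Si](C)(C)C[C@@H]1C[C@H]1C=O | intermediate
20 | (2E)-3-{(1S,2R)-2-[(trimethylsilyl)methyl]cyclopropyl}prop-2-enal | C[Si](C)(C)C[C@@H]1C[C@H]1/C=C/C=O | intermediate
21 | (3S)-3-({(7R)-7-ethyl-3-methoxy-8-[(1-phenyl-1H-tetrazol-5-yl)sulfonyl]oct-4-yn-3-yl}peroxy)-3-{(1R,2R)-2-[(trimethylsilyl)methyl]cyclopropyl}propanal (both ketal epimers) | C[Si](C)(C)C[C@@H]1C[C@H]1[C@H](CC=O)OOC(OC)(CC)C#CC[C@@H](CC)CS(=O)(=O)c1nnnn1-c1ccccc1 | intermediate
22 | (3S)-3-({(7R)-7-ethyl-3-methoxy-8-[(1-phenyl-1H-tetrazol-5-yl)sulfonyl]oct-4-yn-3-yl}peroxy)-3-{(1R,2R)-2-[(trimethylsilyl)methyl]cyclopropyl}propanoic acid | C[Si](C)(C)C[C@@H]1C[C@H]1[C@H](CC(=O)O)OOC(OC)(CC)C#CC[C@@H](CC)CS(=O)(=O)c1nnnn1-c1ccccc1 | intermediate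
23 | methyl (3S)-3-({(7R)-7-ethyl-3-methoxy-8-[(1-phenyl-1H-tetrazol-5-yl)sulfonyl]oct-4-yn-3-yl}peroxy)-3-{(1R,2R)-2-[(trimethylsilyl)methyl]cyclopropyl}propanoate | C[Si](C)(C)C[C@@H]1C[C@H]1[C@H](CC(=O)OC)OOC(OC)(CC)C#CC[C@@H](CC)CS(=O)(=O)c1nnnn1-c1ccccc1 | intermediate
24 | methyl 2-[(3S,4R,6R)-4-ethenyl-6-ethyl-6-{(4R)-4-ethyl-5-[(1-phenyl-1H-tetrazol-5-yl)sulfonyl]pent-1-yn-1-yl}-1,2-dioxan-3-yl]acetate | O=S(=O)(C[C@H](CC)CC#C[C@@]1(CC)C[C@H](C=C)[C@H](CC(=O)OC)OO1)c1nnnn1-c1ccccc1 | intermediate
25 | methyl 2-[(3S,4S,6S)-4,6-diethyl-6-{(4R)-4-ethyl-5-[(1-phenyl-1H-tetrazol-5-yl)sulfonyl]pentyl}-1,2-dioxan-3-yl]acetate | O=S(=O)(C[C@H](CC)CCC[C@@]1(CC)C[C@H](CC)[C@H](CC(=O)OC)OO1)c1nnnn1-c1ccccc1 | intermediate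
26 | propanal | CCC=O | starting material
27 | methyl 2-[(3S,4S,6S)-4,6-diethyl-6-[(4R,5E)-4-ethyloct-5-en-1-yl]-1,2-dioxan-3-yl]acetate | CC/C=C/[C@H](CC)CCC[C@@]1(CC)C[C@H](CC)[C@H](CC(=O)OC)OO1 | target

**Step count and risks**

Total steps: 16. Longest linear sequence: 12 (steps 1–6, then 11–16); the cyclopropane arm (steps 7–10) joins at step 11.

Steps most likely to fail:

1. Step 14 (the proposed new method). The cyclopropane σ bond may be too weak a nucleophile, so that the peroxycarbenium ion is consumed by alkyl migration to oxygen or by capture at an oxygen atom before the C–C bond forms; facial control at C6 could also be eroded. The fallback uses the known Lewis-acid cyclisation of a peroxyketal onto a tethered alkene (Prins-type) and sets out from hydroperoxide 11 (with ylide 18), coming back at 25. Commercial 2-methylidenebutanal is homologated with 18 to (2E)-4-methylidenehex-2-enal F1. Iminium-catalysed peroxidation of F1 with 11 under the conditions of step 11 should give (3S)-peroxy aldehyde F2. Pinnick oxidation gives acid F3 and TMSCHN2 the methyl ester F4. TMSOTf with 2,6-di-tert-butylpyridine in CH2Cl2 at −78 °C should then close the ring by 6-endo attack of the alkene CH2 on the peroxycarbenium ion, the tertiary C4 cation losing a proton to give 3,6-dihydro-1,2-dioxine F5. In this closure A(1,2) strain with the C4 ethyl group should hold the C3 chain axial, and the alkynyl group again takes the axial position at C6. Exhaustive diimide reduction of the alkyne and of the ring alkene, the latter from the face opposite the axial C3 chain, returns to 25.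

2. Step 11. The peroxy enamine may collapse to the epoxy aldehyde with expulsion of the ketone fragment, or the bulk of hydroperoxide 11 may lower the facial selectivity at C3. The fallback assembles the peroxyketal in two stages, setting out from enal 20 and coming back at 21. The simple reagent 2-methoxypropan-2-yl hydroperoxide F6 (from ozonolysis of 2,3-dimethylbut-2-ene in MeOH) is added to 20 under the same iminium catalysis to give peroxy aldehyde F7. Acid-catalysed peroxyketal exchange of F7 with ketal 10, isolated for this purpose after the first stage of step 6 (PPTS, CH2Cl2, removal of 2,2-dimethoxypropane under reduced pressure), should then give 21.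

3. Step 15. Diimide transfer may stall at the hindered (Z)-alkene stage of the internal alkyne, and prolonged treatment may slowly erode the O–O bond. The fallback separates the two reductions and changes the hydrogen source for the alkyne, setting out from 24 and coming back at 25. A few equivalents of diimide should reduce only the monosubstituted vinyl group and give the 4-ethyl alkyne F8. The alkyne is then saturated with H2 over PtO2 in EtOAc at room temperature; a hindered dialkyl peroxide of this kind is expected to survive brief heterogeneous hydrogenation.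

**Further compounds**

F1 | step 14 | (2E)-4-methylidenehex-2-enal | C=C(CC)/C=C/C=O
F2 | step 14 | (3S)-3-({(7R)-7-ethyl-3-methoxy-8-[(1-phenyl-1H-tetrazol-5-yl)sulfonyl]oct-4-yn-3-yl}peroxy)-4-methylidenehexanal | C=C(CC)[C@H](CC=O)OOC(OC)(CC)C#CC[C@@H](CC)CS(=O)(=O)c1nnnn1-c1ccccc1
F3 | step 14 | (3S)-3-({(7R)-7-ethyl-3-methoxy-8-[(1-phenyl-1H-tetrazol-5-yl)sulfonyl]oct-4-yn-3-yl}peroxy)-4-methylidenehexanoic acid | C=C(CC)[C@H](CC(=O)O)OOC(OC)(CC)C#CC[C@@H](CC)CS(=O)(=O)c1nnnn1-c1ccccc1
F4 | step 14 | methyl (3S)-3-({(7R)-7-ethyl-3-methoxy-8-[(1-phenyl-1H-tetrazol-5-yl)sulfonyl]oct-4-yn-3-yl}peroxy)-4-methylidenehexanoate | C=C(CC)[C@H](CC(=O)OC)OOC(OC)(CC)C#CC[C@@H](CC)CS(=O)(=O)c1nnnn1-c1ccccc1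
F5 | step 14 | methyl 2-[(3S,6R)-4,6-diethyl-6-{(4R)-4-ethyl-5-[(1-phenyl-1H-tetrazol-5-yl)sulfonyl]pent-1-yn-1-yl}-3,6-dihydro-1,2-dioxin-3-yl]acetate | O=S(=O)(C[C@H](CC)CC#C[C@@]1(CC)C=C(CC)[C@H](CC(=O)OC)OO1)c1nnnn1-c1ccccc1
F6 | step 11 | 2-methoxypropan-2-yl hydroperoxide | COC(C)(C)OO
F7 | step 11 | (3S)-3-[(2-methoxypropan-2-yl)peroxy]-3-{(1R,2R)-2-[(trimethylsilyl)methyl]cyclopropyl}propanal | C[Si](C)(C)C[C@@H]1C[C@H]1[C@H](CC=O)OOC(C)(C)OC
F8 | step 15 | methyl 2-[(3S,4S,6R)-4,6-diethyl-6-{(4R)-4-ethyl-5-[(1-phenyl-1H-tetrazol-5-yl)sulfonyl]pent-1-yn-1-yl}-1,2-dioxan-3-yl]acetate | O=S(=O)(C[C@H](CC)CC#C[C@@]1(CC)C[C@H](CC)[C@H](CC(=O)OC)OO1)c1nnnn1-c1ccccc1
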